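**Retrosynthetic overview**

1. The C40 polyene is cut last at the central C15–C15' single bond (Stille coupling) into two C20 halves: a polyenyl stannane carrying the trimethylcyclohexadienylidene end group and a polyenyl iodide carrying the silyl-protected hydroxy end group. Each half is a ring C14 trienal plus a C6 dienylphosphonate (HWE at C10=C11 and C10'=C11').
2. Both ring trienals come from one achiral cross-conjugated dienone. γ-Enolisation, triflation and methylation give the 2,4-diene end group; asymmetric β-borylation/oxidation (sets C3' as S), α-enol triflation and methylation give the 4-en-3-ol end group.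
3. The dienone comes (Saegusa–Ito) from an (E)-2-dienylidene-3,3-dimethylcyclohexanone. This is made in the key step by a 1,2-shift ring expansion of a 1-enynyl-2,2-dimethylcyclopentan-1-ol, itself from 2,2-dimethylcyclopentanone and a C6 enyne.
4. Enabling feature: in the end-group ring C1–C6 the exocyclic C6=C7 bond lies between the quaternary C1 (CMe2: migrates well, has no H, blocks aromatisation) and C5, whose methyl on sp2 carbon is a ketone in disguise. C6 and C7 can therefore be the two carbons of an alkyne, and C8 cis to C1 is what an anti 1,2-shift onto that alkyne delivers.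
5. Ring order: the purchased cyclopentane becomes the six-membered ring once (step 5); that one ring serves both end groups and no other ring is formed.

Key step: step 5

Remark: carotenoid-style labels are used (ring C1–C6, chain C7–C15; primes for the hydroxylated half); TBS = tert-butyldimethylsilyl. In both end groups C8 (C8') is cis to the CMe2 ring carbon across the exocyclic double bond, as the target SMILES encodes.

Assumption: the Josiphos enantiomer used in step 11 is the one that converts cyclohex-2-enone into (S)-3-hydroxycyclohexanone under the same conditions; the same enantioface preference is assumed for the dienone.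

**Route**

Step 1
Reactants: 1 3-(trimethylsilyl)prop-2-ynal; 2 ethyl 2-(triphenyl-λ5-phosphanylidene)propanoate
Product: 3 ethyl (2E)-2-methyl-5-(trimethylsilyl)pent-2-en-4-ynoate
Conditions: CH2Cl2, 0 °C → rt
Reagents that add atoms: none
Why: Wittig olefination with a stabilised α-methyl ylide should give the E-trisubstituted enoate, which fixes the later C8=C9 geometry (C7 and C10 trans).

Step 2
Reactants: 3 ethyl (2E)-2-methyl-5-(trimethylsilyl)pent-2-en-4-ynoate
Product: 4 (2E)-2-methyl-5-(trimethylsilyl)pent-2-en-4-yn-1-ol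
Conditions: DIBAL-H (2.2 equiv), CH2Cl2, −78 °C; Rochelle salt
Reagents that add atoms: none
Why: DIBAL-H 1,2-reduction of an α,β-unsaturated ester should give the allylic alcohol without touching the silylalkyne or the olefin geometry.

Step 3
Reactants: 4 (2E)-2-methyl-5-(trimethylsilyl)pent-2-en-4-yn-1-ol
Product: 5 tert-butyl(dimethyl){[(2E)-2-methyl-5-(trimethylsilyl)pent-2-en-4-yn-1-yl]oxy}silane
Conditions: TBSCl, imidazole, CH2Cl2, rt
Reagents that add atoms: tert-butyldimethylsilyl chloride CC(C)(C)[Si](C)(C)Cl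
Why: Imidazole-mediated silylation of a primary allylic alcohol is routine and gives a group that survives the organometallic, gold and enolate steps.

Step 4
Reactants: 5 tert-butyl(dimethyl){[(2E)-2-methyl-5-(trimethylsilyl)pent-2-en-4-yn-1-yl]oxy}silane; 6 2,2-dimethylcyclopentan-1-one
Product: 8 1-[(3E)-5-(TBSO)-4-methylpent-3-en-1-yn-1-yl]-2,2-dimethylcyclopentan-1-ol (racemic), via lithium acetylide 7 (not isolated)
Conditions: MeLi·LiBr, THF, 0 °C → rt; then 6, −78 → 0 °C; aq NH4Cl
Reagents that add atoms: none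
Why: MeLi should cleave the alkynyl–SiMe3 bond selectively to the lithium acetylide, which adds 1,2 to the ketone (acetylide addition); the new carbinol centre is racemic and is erased in step 5.

Step 5
Reactants: 8 1-[(3E)-5-(TBSO)-4-methylpent-3-en-1-yn-1-yl]-2,2-dimethylcyclopentan-1-ol
Product: 9 (2E)-2-[(2E)-4-(TBSO)-3-methylbut-2-en-1-ylidene]-3,3-dimethylcyclohexan-1-one
Conditions: [(4-CF3C6H4)3P]AuCl (3 mol%), AgSbF6 (3 mol%), CH2Cl2, 4 Å MS, 0 °C → rt
Reagents that add atoms: none
Why: Proposed new method: cationic Au(I) should π-activate the alkyne anti to the C1–C2 ring bond, the quaternary CMe2 carbon then shifts from the carbinol carbon to the proximal alkyne carbon while O–H becomes C=O (semipinacol), and retentive protodeauration of the alkenylgold releases the catalyst; the six-membered ring is thus closed by migration of an existing ring bond (insertion of the alkyne carbon into the cyclopentane), not by a cyclisation. The closest known reaction type is the Au(I)-catalysed ring expansion of 1-alkynylcyclopropanols and 1-alkynylcyclobutanols to (E)-alkylidenecycloalkanones, and the iodonium-triggered expansion of 1-(haloethynyl)cyclopentanols to 2-(dihalomethylidene)cyclohexanones shows that an unstrained cyclopentanol bond can migrate to an activated alkyne with the more substituted carbon moving; here C=O formation and relief of the congestion between the carbinol and CMe2 carbons replace ring strain as driving force. No stereocentre is created (the carbinol centre is destroyed); the element set is the exocyclic double bond, where anti addition of the migrating carbon and gold followed by retentive protonation should place the dienyl chain cis to CMe2 and trans to C=O (E), which is the C6=C7 arrangement of both end groups and is probably not the thermodynamically preferred one for the ketone. The step needs CMe2 rather than CH2 migration (secured by the gem-dimethyl group), ring expansion rather than Meyer–Schuster rearrangement or hydration (dry medium, non-nucleophilic SbF6−, electron-poor phosphine), and an inert allylic silyl ether (its E geometry keeps the oxygen away from the alkyne).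

Step 6
Reactants: 9 (2E)-2-[(2E)-4-(TBSO)-3-methylbut-2-en-1-ylidene]-3,3-dimethylcyclohexan-1-one
Product: 11 (6E)-6-[(2E)-4-(TBSO)-3-methylbut-2-en-1-ylidene]-5,5-dimethylcyclohex-2-en-1-one, via trimethylsilyl enol ether 10 (not isolated)
Conditions: LDA, TMSCl, THF, −78 °C; then Pd(OAc)2 (1.1 equiv), MeCN, rt
Reagents that add atoms: none
Why: Saegusa–Ito dehydrogenation: the only α-CH2 is enolised kinetically and the silyl enol ether should give the enone by Pd(II)-mediated β-hydride elimination, the exocyclic double bond not being involved.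

Step 7
Reactants: 11 (6E)-6-[(2E)-4-(TBSO)-3-methylbut-2-en-1-ylidene]-5,5-dimethylcyclohex-2-en-1-one
Product: 13 (6E)-6-[(2E)-4-(TBSO)-3-methylbut-2-en-1-ylidene]-5,5-dimethylcyclohexa-1,3-dien-1-yl trifluoromethanesulfonate, via potassium dienolate 12 (not isolated)
Conditions: KHMDS, THF, −78 °C; PhNTf2, −78 → 0 °C
Reagents that add atoms: N-phenylbis(trifluoromethanesulfonimide) FC(F)(F)S(=O)(=O)N(c1ccccc1)S(=O)(=O)C(F)(F)F
Why: The ketone has no α-hydrogen, so kinetic deprotonation should occur at the ring γ-CH2 to give the linear dienolate, whose O-triflation (enol triflate formation) fixes the C2=C3/C4=C5 diene and leaves the cross-conjugated exocyclic bond untouched.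

Step 8
Reactants: 13 (6E)-6-[(2E)-4-(TBSO)-3-methylbut-2-en-1-ylidene]-5,5-dimethylcyclohexa-1,3-dien-1-yl trifluoromethanesulfonate
Product: 14 tert-butyl(dimethyl){[(2E,4Z)-2-methyl-4-(2,6,6-trimethylcyclohexa-2,4-dien-1-ylidene)but-2-en-1-yl]oxy}silane
Conditions: MeZnCl, Pd(PPh3)4 (5 mol%), THF, rt
Reagents that add atoms: methylzinc chloride C[Zn]Cl
Why: Negishi coupling of an alkenyl triflate with retention should install the C5 methyl group and complete the blocked trienylidene ring.

Step 9
Reactants: 14 tert-butyl(dimethyl){[(2E,4Z)-2-methyl-4-(2,6,6-trimethylcyclohexa-2,4-dien-1-ylidene)but-2-en-1-yl]oxy}silane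
Product: 15 (2E,4Z)-2-methyl-4-(2,6,6-trimethylcyclohexa-2,4-dien-1-ylidene)but-2-en-1-ol
Conditions: TBAF, THF, 0 °C
Reagents that add atoms: none
Why: Fluoride desilylation is neutral to basic and should not disturb the acid-sensitive cross-conjugated triene.

Step 10
Reactants: 15 (2E,4Z)-2-methyl-4-(2,6,6-trimethylcyclohexa-2,4-dien-1-ylidene)but-2-en-1-ol
Product: 16 (2E,4Z)-2-methyl-4-(2,6,6-trimethylcyclohexa-2,4-dien-1-ylidene)but-2-enal
Conditions: MnO2, CH2Cl2, rt, dark
Reagents that add atoms: none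
Why: MnO2 oxidises allylic alcohols selectively to enals under neutral conditions, so double-bond geometry should be kept.

Step 11
Reactants: 11 (6E)-6-[(2E)-4-(TBSO)-3-methylbut-2-en-1-ylidene]-5,5-dimethylcyclohex-2-en-1-one
Product: 18 (2E,5S)-5-hydroxy-2-[(2E)-4-(TBSO)-3-methylbut-2-en-1-ylidene]-3,3-dimethylcyclohexan-1-one, via pinacolboryl ketone 17 (not isolated)
Conditions: CuCl (3 mol%), NaOtBu (5 mol%), Josiphos SL-J001 (3.5 mol%, enantiomer per assumption), B2pin2, MeOH, THF, rt; then NaBO3·4H2O, THF–H2O, 0 °C → rt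
Reagents that add atoms: sodium perborate [Na+].[Na+].O[B-]1(O)OO[B-](O)(O)OO1
Why: Copper-catalysed asymmetric β-borylation of a cyclic enone should occur at the unhindered endocyclic β-CH (the exocyclic β-carbon is shielded by CMe2) and retentive oxidation gives the carbinol; the chiral bisphosphine–copper boryl complex sets the stereocentre (5S here, C3' S in the target).

Step 12
Reactants: 18 (2E,5S)-5-hydroxy-2-[(2E)-4-(TBSO)-3-methylbut-2-en-1-ylidene]-3,3-dimethylcyclohexan-1-one
Product: 19 (2E,5S)-5-(TBSO)-2-[(2E)-4-(TBSO)-3-methylbut-2-en-1-ylidene]-3,3-dimethylcyclohexan-1-one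
Conditions: TBSCl, imidazole, DMF, rt
Reagents that add atoms: tert-butyldimethylsilyl chloride CC(C)(C)[Si](C)(C)Cl
Why: Silylation under weakly basic conditions should protect the β-hydroxy ketone without β-elimination or epimerisation.

Step 13
Reactants: 19 (2E,5S)-5-(TBSO)-2-[(2E)-4-(TBSO)-3-methylbut-2-en-1-ylidene]-3,3-dimethylcyclohexan-1-one
Product: 21 (3S,6E)-3-(TBSO)-6-[(2E)-4-(TBSO)-3-methylbut-2-en-1-ylidene]-5,5-dimethylcyclohex-1-en-1-yl trifluoromethanesulfonate, via potassium enolate 20 (not isolated)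
Conditions: KHMDS, THF, −78 °C; PhNTf2, −78 → −20 °C
Reagents that add atoms: N-phenylbis(trifluoromethanesulfonimide) FC(F)(F)S(=O)(=O)N(c1ccccc1)S(=O)(=O)C(F)(F)F
Why: Kinetic enolisation can only occur at the single α-CH2 and the β-silyloxy enolate should be stable at −78 °C, so O-triflation (enol triflate formation) gives the C4'=C5' triflate with the stereocentre intact.

Step 14
Reactants: 21 (3S,6E)-3-(TBSO)-6-[(2E)-4-(TBSO)-3-methylbut-2-en-1-ylidene]-5,5-dimethylcyclohex-1-en-1-yl trifluoromethanesulfonate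
Product: 22 tert-butyl{[(1S,4E)-4-[(2E)-4-(TBSO)-3-methylbut-2-en-1-ylidene]-3,5,5-trimethylcyclohex-2-en-1-yl]oxy}dimethylsilane
Conditions: MeZnCl, Pd(PPh3)4 (5 mol%), THF, rt
Reagents that add atoms: methylzinc chloride C[Zn]Cl
Why: Negishi coupling of the alkenyl triflate should install the C5' methyl group; the allylic silyl ether is too poor a leaving group to form a π-allyl complex.

Step 15
Reactants: 22 tert-butyl{[(1S,4E)-4-[(2E)-4-(TBSO)-3-methylbut-2-en-1-ylidene]-3,5,5-trimethylcyclohex-2-en-1-yl]oxy}dimethylsilane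
Product: 23 (2E,4E)-4-[(4S)-4-(TBSO)-2,6,6-trimethylcyclohex-2-en-1-ylidene]-2-methylbut-2-en-1-ol
Conditions: HF·pyridine, pyridine, THF, 0 °C
Reagents that add atoms: none
Why: Buffered HF·pyridine should cleave the unhindered primary silyl ether much faster than the secondary ring silyl ether (steric differentiation).

Step 16
Reactants: 23 (2E,4E)-4-[(4S)-4-(TBSO)-2,6,6-trimethylcyclohex-2-en-1-ylidene]-2-methylbut-2-en-1-ol
Product: 24 (2E,4E)-4-[(4S)-4-(TBSO)-2,6,6-trimethylcyclohex-2-en-1-ylidene]-2-methylbut-2-enal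
Conditions: MnO2, CH2Cl2, rt, dark
Reagents that add atoms: none
Why: Neutral MnO2 oxidation of the primary allylic alcohol should give the trienal while the protected secondary carbinol is untouched.

Step 17
Reactants: 25 (2E)-3-methylpent-2-en-4-yn-1-ol
Product: 26 (2E,4E)-3-methyl-5-(tributylstannyl)penta-2,4-dien-1-ol
Conditions: Bu3SnH, PdCl2(PPh3)2 (2 mol%), THF, 0 °C → rt
Reagents that add atoms: tributyltin hydride CCCC[SnH](CCCC)CCCC
Why: Palladium-catalysed syn hydrostannation of the terminal alkyne should place tin on the terminal carbon and give the E-alkenylstannane (future C14=C15).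

Step 18
Reactants: 26 (2E,4E)-3-methyl-5-(tributylstannyl)penta-2,4-dien-1-ol
Product: 27 [(1E,3E)-5-bromo-3-methylpenta-1,3-dien-1-yl](tributyl)stannane
Conditions: CBr4, PPh3, 2,6-lutidine, CH2Cl2, 0 °C
Reagents that add atoms: carbon tetrabromide BrC(Br)(Br)Br
Why: Appel bromination of the primary allylic alcohol is neutral, so the acid-labile C–Sn bond should survive.

Step 19
Reactants: 27 [(1E,3E)-5-bromo-3-methylpenta-1,3-dien-1-yl](tributyl)stannane
Product: 28 diethyl [(2E,4E)-3-methyl-5-(tributylstannyl)penta-2,4-dien-1-yl]phosphonate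
Conditions: P(OEt)3 (neat), 90 °C
Reagents that add atoms: triethyl phosphite CCOP(OCC)OCC
Why: Michaelis–Arbuzov reaction of a primary allylic bromide should give the linear allylic phosphonate.

Step 20
Reactants: 28 diethyl [(2E,4E)-3-methyl-5-(tributylstannyl)penta-2,4-dien-1-yl]phosphonate
Product: 29 diethyl [(2E,4E)-5-iodo-3-methylpenta-2,4-dien-1-yl]phosphonate
Conditions: I2 (1.05 equiv), CH2Cl2, 0 °C, dark
Reagents that add atoms: iodine II
Why: Iododestannylation is an ipso substitution with retention, so the E-iodide should result while the phosphonate is inert.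

Step 21
Reactants: 28 diethyl [(2E,4E)-3-methyl-5-(tributylstannyl)penta-2,4-dien-1-yl]phosphonate; 16 (2E,4Z)-2-methyl-4-(2,6,6-trimethylcyclohexa-2,4-dien-1-ylidene)but-2-enal
Product: 31 tributyl[(1E,3E,5E,7E,9Z)-3,7-dimethyl-9-(2,6,6-trimethylcyclohexa-2,4-dien-1-ylidene)nona-1,3,5,7-tetraen-1-yl]stannane, via sodium phosphonate anion 30 (not isolated)
Conditions: NaHMDS, THF, −78 °C; then 16, −78 → 0 °C
Reagents that add atoms: none
Why: Horner–Wadsworth–Emmons olefination of an allylic phosphonate anion with an enal should form C10=C11 with E selectivity and keep the existing double bonds.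

Step 22
Reactants: 29 diethyl [(2E,4E)-5-iodo-3-methylpenta-2,4-dien-1-yl]phosphonate; 24 (2E,4E)-4-[(4S)-4-(TBSO)-2,6,6-trimethylcyclohex-2-en-1-ylidene]-2-methylbut-2-enal
Product: 33 tert-butyl{[(1S,4E)-4-[(2E,4E,6E,8E)-9-iodo-3,7-dimethylnona-2,4,6,8-tetraen-1-ylidene]-3,5,5-trimethylcyclohex-2-en-1-yl]oxy}dimethylsilane, via sodium phosphonate anion 32 (not isolated)
Conditions: NaHMDS, THF, −78 °C; then 24, −78 → 0 °C
Reagents that add atoms: none
Why: The same E-selective Horner–Wadsworth–Emmons olefination should form C10'=C11'; the aldehyde is the electrophile so no carbanion is placed next to the allylic silyloxy group.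

Step 23
Reactants: 31 tributyl[(1E,3E,5E,7E,9Z)-3,7-dimethyl-9-(2,6,6-trimethylcyclohexa-2,4-dien-1-ylidene)nona-1,3,5,7-tetraen-1-yl]stannane; 33 tert-butyl{[(1S,4E)-4-[(2E,4E,6E,8E)-9-iodo-3,7-dimethylnona-2,4,6,8-tetraen-1-ylidene]-3,5,5-trimethylcyclohex-2-en-1-yl]oxy}dimethylsilane
Product: 34 tert-butyldimethylsilyl ether of the target (3'-O-TBS anhydroeschscholtzxanthin)
Conditions: Pd2(dba)3 (2.5 mol%), AsPh3 (20 mol%), NMP, rt, dark
Reagents that add atoms: none
Why: Stille coupling of an alkenylstannane with an alkenyl iodide proceeds with retention at both partners at room temperature and should form the central C15–C15' bond without isomerising the polyene.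

Step 24
Reactants: 34 tert-butyldimethylsilyl ether of the target
Product: 35 anhydroeschscholtzxanthin (target)
Conditions: TBAF, THF, 0 °C → rt, dark; crystallisation
Reagents that add atoms: none
Why: Fluoride desilylation avoids acid, which would ionise the allylic C3' oxygen, so the 3'S carbinol and all double-bond geometries should be preserved.

**Compound list**

1 | 3-(trimethylsilyl)prop-2-ynal | C[Si](C)(C)C#CC=O | starting material
2 | ethyl 2-(triphenyl-λ5-phosphanylidene)propanoate | CCOC(=O)C(C)=P(c1ccccc1)(c1ccccc1)c1ccccc1 | starting material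
3 | ethyl (2E)-2-methyl-5-(trimethylsilyl)pent-2-en-4-ynoate | CCOC(=O)/C(C)=C/C#C[Si](C)(C)C | intermediate
4 | (2E)-2-methyl-5-(trimethylsilyl)pent-2-en-4-yn-1-ol | OC/C(C)=C/C#C[Si](C)(C)C | intermediate
5 | tert-butyl(dimethyl){[(2E)-2-methyl-5-(trimethylsilyl)pent-2-en-4-yn-1-yl]oxy}silane | CC(C)(C)[Si](C)(C)OC/C(C)=C/C#C[Si](C)(C)C | intermediate
6 | 2,2-dimethylcyclopentan-1-one | CC1(C)CCCC1=O | starting material
7 | [(3E)-5-(TBSO)-4-methylpent-3-en-1-yn-1-yl]lithium (lithium acetylide) | [Li]C#C/C=C(C)/CO[Si](C)(C)C(C)(C)C | intermediate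
8 | 1-[(3E)-5-(TBSO)-4-methylpent-3-en-1-yn-1-yl]-2,2-dimethylcyclopentan-1-ol (racemic) | CC1(C)CCCC1(O)C#C/C=C(C)/CO[Si](C)(C)C(C)(C)C | intermediate
9 | (2E)-2-[(2E)-4-(TBSO)-3-methylbut-2-en-1-ylidene]-3,3-dimethylcyclohexan-1-one | O=C1CCCC(C)(C)\C1=C/C=C(C)/CO[Si](C)(C)C(C)(C)C | intermediate
10 | {[(6E)-6-[(2E)-4-(TBSO)-3-methylbut-2-en-1-ylidene]-5,5-dimethylcyclohex-1-en-1-yl]oxy}trimethylsilane (trimethylsilyl enol ether) | C[Si](C)(C)OC1=CCCC(C)(C)\C1=C/C=C(C)/CO[Si](C)(C)C(C)(C)C | intermediate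
11 | (6E)-6-[(2E)-4-(TBSO)-3-methylbut-2-en-1-ylidene]-5,5-dimethylcyclohex-2-en-1-one | O=C1C=CCC(C)(C)\C1=C/C=C(C)/CO[Si](C)(C)C(C)(C)C | intermediate
12 | potassium (6E)-6-[(2E)-4-(TBSO)-3-methylbut-2-en-1-ylidene]-5,5-dimethylcyclohexa-1,3-dien-1-olate (potassium dienolate) | [K+].[O-]C1=CC=CC(C)(C)\C1=C/C=C(C)/CO[Si](C)(C)C(C)(C)C | intermediate
13 | (6E)-6-[(2E)-4-(TBSO)-3-methylbut-2-en-1-ylidene]-5,5-dimethylcyclohexa-1,3-dien-1-yl trifluoromethanesulfonate | O=S(=O)(OC1=CC=CC(C)(C)\C1=C/C=C(C)/CO[Si](C)(C)C(C)(C)C)C(F)(F)F | intermediate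
14 | tert-butyl(dimethyl){[(2E,4Z)-2-methyl-4-(2,6,6-trimethylcyclohexa-2,4-dien-1-ylidene)but-2-en-1-yl]oxy}silane | CC1=CC=CC(C)(C)\C1=C/C=C(C)/CO[Si](C)(C)C(C)(C)C | intermediate
15 | (2E,4Z)-2-methyl-4-(2,6,6-trimethylcyclohexa-2,4-dien-1-ylidene)but-2-en-1-ol | CC1=CC=CC(C)(C)\C1=C/C=C(C)/CO | intermediate
16 | (2E,4Z)-2-methyl-4-(2,6,6-trimethylcyclohexa-2,4-dien-1-ylidene)but-2-enal | CC1=CC=CC(C)(C)\C1=C/C=C(C)/C=O | intermediate
17 | (2E,5S)-2-[(2E)-4-(TBSO)-3-methylbut-2-en-1-ylidene]-3,3-dimethyl-5-(4,4,5,5-tetramethyl-1,3,2-dioxaborolan-2-yl)cyclohexan-1-one (pinacolboryl ketone) | O=C1C[C@@H](B2OC(C)(C)C(C)(C)O2)CC(C)(C)\C1=C/C=C(C)/CO[Si](C)(C)C(C)(C)C | intermediate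
18 | (2E,5S)-5-hydroxy-2-[(2E)-4-(TBSO)-3-methylbut-2-en-1-ylidene]-3,3-dimethylcyclohexan-1-one | O=C1C[C@@H](O)CC(C)(C)\C1=C/C=C(C)/CO[Si](C)(C)C(C)(C)C | intermediate
19 | (2E,5S)-5-(TBSO)-2-[(2E)-4-(TBSO)-3-methylbut-2-en-1-ylidene]-3,3-dimethylcyclohexan-1-one | O=C1C[C@@H](O[Si](C)(C)C(C)(C)C)CC(C)(C)\C1=C/C=C(C)/CO[Si](C)(C)C(C)(C)C | intermediate
20 | potassium (3S,6E)-3-(TBSO)-6-[(2E)-4-(TBSO)-3-methylbut-2-en-1-ylidene]-5,5-dimethylcyclohex-1-en-1-olate (potassium enolate) | [K+].[O-]C1=C[C@@H](O[Si](C)(C)C(C)(C)C)CC(C)(C)\C1=C/C=C(C)/CO[Si](C)(C)C(C)(C)C | intermediate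
21 | (3S,6E)-3-(TBSO)-6-[(2E)-4-(TBSO)-3-methylbut-2-en-1-ylidene]-5,5-dimethylcyclohex-1-en-1-yl trifluoromethanesulfonate | O=S(=O)(OC1=C[C@@H](O[Si](C)(C)C(C)(C)C)CC(C)(C)\C1=C/C=C(C)/CO[Si](C)(C)C(C)(C)C)C(F)(F)F | intermediate
22 | tert-butyl{[(1S,4E)-4-[(2E)-4-(TBSO)-3-methylbut-2-en-1-ylidene]-3,5,5-trimethylcyclohex-2-en-1-yl]oxy}dimethylsilane | CC1=C[C@@H](O[Si](C)(C)C(C)(C)C)CC(C)(C)\C1=C/C=C(C)/CO[Si](C)(C)C(C)(C)C | intermediate
23 | (2E,4E)-4-[(4S)-4-(TBSO)-2,6,6-trimethylcyclohex-2-en-1-ylidene]-2-methylbut-2-en-1-ol | CC1=C[C@@H](O[Si](C)(C)C(C)(C)C)CC(C)(C)\C1=C/C=C(C)/CO | intermediate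
24 | (2E,4E)-4-[(4S)-4-(TBSO)-2,6,6-trimethylcyclohex-2-en-1-ylidene]-2-methylbut-2-enal | CC1=C[C@@H](O[Si](C)(C)C(C)(C)C)CC(C)(C)\C1=C/C=C(C)/C=O | intermediate
25 | (2E)-3-methylpent-2-en-4-yn-1-ol | C#C/C(C)=C/CO | starting material
26 | (2E,4E)-3-methyl-5-(tributylstannyl)penta-2,4-dien-1-ol | CCCC[Sn](CCCC)(CCCC)/C=C/C(C)=C/CO | intermediate
27 | [(1E,3E)-5-bromo-3-methylpenta-1,3-dien-1-yl](tributyl)stannane | CCCC[Sn](CCCC)(CCCC)/C=C/C(C)=C/CBr | intermediate
28 | diethyl [(2E,4E)-3-methyl-5-(tributylstannyl)penta-2,4-dien-1-yl]phosphonate | CCOP(=O)(OCC)C/C=C(C)/C=C/[Sn](CCCC)(CCCC)CCCC | intermediate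
29 | diethyl [(2E,4E)-5-iodo-3-methylpenta-2,4-dien-1-yl]phosphonate | CCOP(=O)(OCC)C/C=C(C)/C=C/I | intermediate
30 | sodium salt of the C1 carbanion of 28 (sodium phosphonate anion) | [Na+].CCOP(=O)(OCC)[CH-]/C=C(C)/C=C/[Sn](CCCC)(CCCC)CCCC | intermediate
31 | tributyl[(1E,3E,5E,7E,9Z)-3,7-dimethyl-9-(2,6,6-trimethylcyclohexa-2,4-dien-1-ylidene)nona-1,3,5,7-tetraen-1-yl]stannane | CC1=CC=CC(C)(C)\C1=C/C=C(C)/C=C/C=C(C)/C=C/[Sn](CCCC)(CCCC)CCCC | intermediate
32 | sodium salt of the C1 carbanion of 29 (sodium phosphonate anion) | [Na+].CCOP(=O)(OCC)[CH-]/C=C(C)/C=C/I | intermediate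
33 | tert-butyl{[(1S,4E)-4-[(2E,4E,6E,8E)-9-iodo-3,7-dimethylnona-2,4,6,8-tetraen-1-ylidene]-3,5,5-trimethylcyclohex-2-en-1-yl]oxy}dimethylsilane | CC1=C[C@@H](O[Si](C)(C)C(C)(C)C)CC(C)(C)\C1=C/C=C(C)/C=C/C=C(C)/C=C/I | intermediate
34 | tert-butyldimethylsilyl ether of the target (3'-O-TBS anhydroeschscholtzxanthin) | CC1=CC=CC(C)(C)\C1=C/C=C(C)/C=C/C=C(C)/C=C/C=C/C(C)=C/C=C/C(C)=C/C=C1/C(C)=C[C@@H](O[Si](C)(C)C(C)(C)C)CC1(C)C | intermediate
35 | anhydroeschscholtzxanthin, the (S)-configured retro-carotenol of the task | CC1=CC=CC(C)(C)\C1=C/C=C(C)/C=C/C=C(C)/C=C/C=C/C(C)=C/C=C/C(C)=C/C=C1/C(C)=C[C@@H](O)CC1(C)C | target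

**Step count and risks**

Total step count: 24. Longest linear sequence: 15 steps (steps 1–6, 11–16, 22–24).

The three steps most likely to fail:

Step 5 (proposed new method). The unstrained cyclopentanol bond may fail to migrate to the gold-activated enyne, so that a 1,3-hydroxyl shift or hydration takes over, or adventitious acid may isomerise the kinetically formed exocyclic double bond. The fallback runs the ring expansion in its known halonium form and attaches the diene afterwards; it sets out from 6 and comes back at 9.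
- Ketone 6 is treated with ethynylmagnesium bromide to give 1-ethynyl-2,2-dimethylcyclopentan-1-ol F1.
- Bromination at the alkyne terminus (NBS, cat. AgNO3, acetone) gives 1-(bromoethynyl)-2,2-dimethylcyclopentan-1-ol F2.
- I2 and [hydroxy(tosyloxy)iodo]benzene in MeCN should expand the ring to (2Z)-2-[bromo(iodo)methylidene]-3,3-dimethylcyclohexan-1-one F3. This is the known reaction of 1-(haloethynyl)cyclopentanols, in which the more substituted carbon migrates anti to the incoming iodine, so bromine ends cis to CMe2.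
- Chemoselective Pd(PPh3)4/Bu3SnH reduction of the C–I bond with retention gives (2E)-2-(bromomethylidene)-3,3-dimethylcyclohexan-1-one F4.
- The coupling partner is made from propargyl alcohol: zirconium-catalysed methylalumination to the (E)-alkenylalane F5 (not isolated), iodinolysis to (2E)-3-iodo-2-methylprop-2-en-1-ol F6, silylation to tert-butyl{[(2E)-3-iodo-2-methylprop-2-en-1-yl]oxy}dimethylsilane F7, and t-BuLi then Bu3SnCl to tert-butyl(dimethyl){[(2E)-2-methyl-3-(tributylstannyl)prop-2-en-1-yl]oxy}silane F8.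
- Stille coupling of F4 with F8 (Pd2(dba)3, AsPh3, CuI, NMP) with retention at both partners gives 9.

Step 11. Enantiofacial discrimination on this 6-alkylidene enone may be poor, or the copper boryl may add in part to the exocyclic dienone. The fallback secures the stereocentre by kinetic resolution instead of catalyst control; it sets out from 11 and comes back at 18.
- Dienone 11 is borylated with an achiral ligand (CuCl, Xantphos, B2pin2, MeOH) to the racemic pinacolboryl ketone F9 (not isolated) and oxidised with sodium perborate to the racemic hydroxy ketone F10.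
- A Burkholderia cepacia lipase with vinyl acetate in MTBE is expected to acylate the 5S alcohol to the (5S)-acetate F11 and leave the (5R)-alcohol F12. This follows the empirical size rule for ring carbinols with the CMe2 side as the large group, as in the 3-hydroxy-β-ionone series.
- After chromatographic separation, F11 is hydrolysed by the same lipase in phosphate buffer (no base, so no β-elimination) to give 18.

Step 7. Deprotonation may occur at the exocyclic ε-positions (C9 methyl, C10 methylene) instead of the ring γ-CH2, which would give isomeric triflates and scramble C6=C7. The fallback makes the dienylidene end group by the branch in which enolisation is unambiguous and then dehydrates it, following the anhydro relationship of the two end groups; it sets out from 24 and comes back at 16.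
- A portion of aldehyde 24 (racemic material would serve equally) is desilylated with TBAF/AcOH to (2E,4E)-4-[(4S)-4-hydroxy-2,6,6-trimethylcyclohex-2-en-1-ylidene]-2-methylbut-2-enal F13.
- Mesylation (MsCl, Et3N, −20 °C) gives the allylic mesylate F14 (not isolated), which is treated with DBU.
- Only C2 carries β-hydrogens, so E2 elimination should give the 2,4-diene, which is 16.

**Further compounds**

F1 | step 5 | 1-ethynyl-2,2-dimethylcyclopentan-1-ol | CC1(C)CCCC1(O)C#C
F2 | step 5 | 1-(bromoethynyl)-2,2-dimethylcyclopentan-1-ol | CC1(C)CCCC1(O)C#CBr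
F3 | step 5 | (2Z)-2-[bromo(iodo)methylidene]-3,3-dimethylcyclohexan-1-one | O=C1CCCC(C)(C)\C1=C(/Br)I
F4 | step 5 | (2E)-2-(bromomethylidene)-3,3-dimethylcyclohexan-1-one | O=C1CCCC(C)(C)\C1=C/Br
F5 | step 5 | dimethyl{(1E)-3-[(dimethylalumanyl)oxy]-2-methylprop-1-en-1-yl}alumane (alkenylalane) | C[Al](C)OC/C(C)=C/[Al](C)C
F6 | step 5 | (2E)-3-iodo-2-methylprop-2-en-1-ol | OC/C(C)=C/I
F7 | step 5 | tert-butyl{[(2E)-3-iodo-2-methylprop-2-en-1-yl]oxy}dimethylsilane | CC(C)(C)[Si](C)(C)OC/C(C)=C/I
F8 | step 5 | tert-butyl(dimethyl){[(2E)-2-methyl-3-(tributylstannyl)prop-2-en-1-yl]oxy}silane | CC(C)(C)[Si](C)(C)OC/C(C)=C/[Sn](CCCC)(CCCC)CCCC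
F9 | step 11 | racemic (2E)-2-[(2E)-4-(TBSO)-3-methylbut-2-en-1-ylidene]-3,3-dimethyl-5-(4,4,5,5-tetramethyl-1,3,2-dioxaborolan-2-yl)cyclohexan-1-one | O=C1CC(B2OC(C)(C)C(C)(C)O2)CC(C)(C)\C1=C/C=C(C)/CO[Si](C)(C)C(C)(C)C
F10 | step 11 | racemic (2E)-5-hydroxy-2-[(2E)-4-(TBSO)-3-methylbut-2-en-1-ylidene]-3,3-dimethylcyclohexan-1-one | O=C1CC(O)CC(C)(C)\C1=C/C=C(C)/CO[Si](C)(C)C(C)(C)C
F11 | step 11 | (1S,4E)-4-[(2E)-4-(TBSO)-3-methylbut-2-en-1-ylidene]-3,3-dimethyl-5-oxocyclohexyl acetate | O=C1C[C@@H](OC(C)=O)CC(C)(C)\C1=C/C=C(C)/CO[Si](C)(C)C(C)(C)C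
F12 | step 11 | (2E,5R)-5-hydroxy-2-[(2E)-4-(TBSO)-3-methylbut-2-en-1-ylidene]-3,3-dimethylcyclohexan-1-one | O=C1C[C@H](O)CC(C)(C)\C1=C/C=C(C)/CO[Si](C)(C)C(C)(C)C
F13 | step 7 | (2E,4E)-4-[(4S)-4-hydroxy-2,6,6-trimethylcyclohex-2-en-1-ylidene]-2-methylbut-2-enal | CC1=C[C@@H](O)CC(C)(C)\C1=C/C=C(C)/C=O
F14 | step 7 | (1S,4E)-3,5,5-trimethyl-4-[(2E)-3-methyl-4-oxobut-2-en-1-ylidene]cyclohex-2-en-1-yl methanesulfonate | CC1=C[C@@H](OS(C)(=O)=O)CC(C)(C)\C1=C/C=C(C)/C=O
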